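- Take the millimolar hour, one millimolar of catalyst working for one hour, as your unit of what a flask has received. This assumes that rate follows catalyst, which is a guess, since no earlier run changes its charge.

| flask | substrate | catalyst | remark | time |
|---|---|---|---|---|
| Friday's | 0.11 M | 15 mM | run made earlier |  |
| alpha | 0.15 M | 25 mM |  | 5.0 h |
| beta | 0.025 M | 50 mM |  | 5.0 h |
| epsilon | 0.40 M | 15 mM |  | 5.0 h |
| gamma | 0.20 M | 30 mM |  | 5.0 h |
| delta | 0.10 M | 15 mM |  | 5.0 h |

Friday's run (percent of the substrate charged)

| time / min | target / % | substrate / % |
|---|---|---|
| 8.00 | 16 | 78 |
| 15.0 | 34 | 61 |
| 30.0 | 48 | 39 |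
| 60.0 | 64 | 20 |
| 120 | 71 | 14 |

(readings scatter by 1.5 percentage points)

- a reading or a percentage of target counts all its forms, free or not
- no earlier run changes the charge of catalyst; that part of a forecast is a guess

- the flasks by amount of target, in percent of the substrate charged, highest first, at 5.0 h (alpha / beta / epsilon / gamma / delta)
- the same order at 1.0 h (alpha / beta / epsilon / gamma / delta)
- the amount of target, in percent of the substrate charged of the flask you put first, at 5.0 h
- the amount of target, in percent of the substrate charged of the flask you put last, at 5.0 h

- In Friday's run substrate stands at 39% after 30.0 min, which in logarithms is 0.409 of a decade for 7.50 mM·h. At fixed catalyst substrate falls pseudo-first-order, so a full decade costs 18.3 mM·h. Call this the decade dose, the catalyst times time that takes substrate down by a factor of 10.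
- Dividing by catalyst gives the first rung of the ladder, the decade time: 22.0 min in beta, 36.7 min in gamma, 44.0 min in alpha and 73.4 min in delta and epsilon. By 1.0 h, then, beta has received 2.73 decade doses, while delta and epsilon have received 0.818.
- The next rung is a stop. At 120 min Friday's substrate reads 14%, which is 0.854 of a decade, although the dose given was 1.64 decade doses. Meanwhile 15.0% of the charge appears in neither column.
- The slowest rung is the run itself. By 5.0 h even delta and epsilon have received 4.09 decade doses, more than the 1.64 that brought Friday's run to its stop. Already at 1.0 h beta, with 2.73 decade doses, has received more than the 1.64 of Friday's stop, while delta and epsilon, with 0.818, have received less. So my own reckoning is that the stops matter for beta at 1.0 h and I expect them to order the flasks at 5.0 h, and one charge cannot tell you how that stop moves.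
- The forecast gives beta > alpha > gamma > delta > epsilon at 5.0 h and beta > gamma > alpha > delta > epsilon at 1.0 h, with 80% for its first flask and 25% for its last. It says: “One run cannot separate a true equilibrium from catalyst killed after a limited number of turnovers”.
- The flasks give epsilon > gamma > alpha > delta > beta at 5.0 h and gamma > alpha > epsilon > delta > beta at 1.0 h. At 5.0 h epsilon, which the forecast put last, holds 89.4%, more than any other flask, and beta, which the forecast put first, holds 30.3%, less than any other flask, with crystals at 0%.

    target + catalyst ⇌ isomer of the product + catalyst, rate k1*[catalyst]*[target] forward; the back reaction follows from the equilibrium constant (K = 1.30, k = 0.00180 M⁻¹ s⁻¹)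
    substrate + catalyst ⇌ target + catalyst, rate k2*[substrate]*[catalyst] forward; the back reaction follows from the equilibrium constant (K = 0.970, k = 0.0340 M⁻¹ s⁻¹)
    crystals ⇌ target, rate k3*(cs3 - [target]) while solid is left; crystals form when [target] > cs3 (solubility = 12.0 mM, k = 0.0380 s⁻¹)
    isomer of the product ⇌ substrate (k = 7.90 × 10⁻⁵ s⁻¹)

- In epsilon half the crystallising up to 5.0 h was done by 0.397 h, and at 1.00 h, after 0.818 decade doses, target with its crystals stood at 72.5%. By 5.00 h, after 4.09 decade doses, substrate stood at 3.57%, isomer of the product had gone from 10.5% at 2.50 h to 7.04%, and crystals had reached 86.4%. A neighbour like epsilon but with 3.70 mM of catalyst received 1.01 decade doses, which reckons to 9.75% substrate; it held 11.8%, with target at 65.9%.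

Readings and results stem from a simulated flask on assumed constants.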